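Numbering follows the farnesyl chain: ring A = C1–C6 (O on C2, C3=C4, Me C15 on C3, Me C14 on C6), ring B = C7–C11 (Me C13 on C7, C11=C12H2). The retrosynthesis cuts the ester C–O bond (caffeic acid 10 + alcohol 9), then takes C2–O back to an alkene CH.
The hydrocarbon left is natural (S,S)-trichodiene 5, whose ring alkene is C2=C3. It is cut at the ring bonds C1–C6 and C7–C11 and at the migrated-methyl bonds C6–C14 and C7–C13, which leads to farnesyl diphosphate 3 and farnesol 1.
Forward: the C15 chain is activated as its diphosphate; one cyclase step closes ring A, then ring B. Oxygen is then placed on C2 with the alkene moving to C3=C4 (nitrosochloride, conjugated oxime, enone), the ketone is reduced and the alcohol acylated.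
Feature that allows the key step: the alcohol part is the intact trichodiene frame, a 1-methylcyclohexene ring (C1–C6) and a 2-methylidenecyclopentane ring (C7–C11) joined through the vicinal quaternary carbons C6(Me)–C7(Me). This is the frame a class I cyclase draws from farnesyl diphosphate.
Stereochemistry: C6 and C7 come from the enzyme, C2 from (R)-CBS reduction of enone 8, the E-alkene from caffeic acid.

Key step: step 3

Remark (assumption on the chemistry): the synthase product is taken to be (4S)-1,4-dimethyl-4-[(1S)-1-methyl-2-methylidenecyclopentyl]cyclohexene, C=C1CCC[C@]1(C)[C@@]1(C)CCC(C)=CC1. An oxygen-free hydrocarbon that keeps the target's C3=C4 alkene, C=C1CCC[C@]1(C)[C@@]1(C)CC=C(C)CC1, would be its C6 epimer, so oxidation of a ring CH2 (SeO2 type) cannot give the target; oxygen is therefore introduced at C2 with allylic shift.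

Step 1
Reactants: 1 (2E,6E)-farnesol
Product: 2 (2E,6E)-farnesyl chloride
Conditions: NCS, Me2S, CH2Cl2, −30 → 0 °C
Reagents that add atoms: N-chlorosuccinimide, O=C1CCC(=O)N1Cl
Why: Corey–Kim chlorination, in which chloride displaces the alkoxysulfonium group at the primary allylic carbon by SN2, so neither allylic transposition nor loss of the 2E geometry is expected.

Step 2
Reactants: 2 (2E,6E)-farnesyl chloride
Product: 3 trisammonium (2E,6E)-farnesyl diphosphate
Conditions: (Bu4N)3HP2O7, MeCN, rt; then Dowex 50W (NH4+ form), aq. NH4HCO3/iPrOH; cellulose chromatography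
Reagents that add atoms: tris(tetrabutylammonium) hydrogen diphosphate, CCCC[N+](CCCC)(CCCC)CCCC.CCCC[N+](CCCC)(CCCC)CCCC.CCCC[N+](CCCC)(CCCC)CCCC.OP(=O)([O-])OP(=O)([O-])[O-]; ammonium hydrogencarbonate (counter-ions), [NH4+].OC(=O)[O-]
Why: SN2 diphosphorylation of a primary allylic halide by the MeCN-soluble diphosphate salt, followed by cation exchange to the water-soluble ammonium form that the enzyme accepts.

Step 3
Reactants: 3 trisammonium (2E,6E)-farnesyl diphosphate
Product: 5 (S,S)-trichodiene, via (3R)-nerolidyl diphosphate 4 (not isolated)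
Conditions: trichodiene synthase (recombinant Fusarium sporotrichioides Tri5), MgCl2, Tris·HCl pH 7.8, glycerol, 30 °C, pentane overlay
Reagents that add atoms: none
Why: Mg2+-assisted ionisation of 3 and return of diphosphate to C3 gives enzyme-bound (3R)-nerolidyl diphosphate 4, whose cisoid conformer re-ionises; C6=C7 then attacks C1, C10=C11 attacks the C7 cation through C11, a 1,4-hydride shift (C6 to C10) follows, methyl C14 moves from C7 to C6, a methyl moves from C11 to C7, and loss of a proton from the remaining C11 methyl gives the methylidene. The closest known reaction type is this very transformation, the native class I cyclisation of farnesyl diphosphate by trichodiene synthase (a cation–olefin bicyclisation followed by Wagner–Meerwein shifts). Ring A closes in a 6-exo mode with respect to the attacking C6=C7 bond (bond C1–C6, charge left outside the ring on C7), ring B in a 5-endo mode (bond C7–C11, charge on ring carbon C10). C6 becomes stereogenic when C14 arrives on the one face of the planar C6 cation that the bound conformer exposes, and C7 when the second methyl arrives on the face fixed by the same fold, so the active-site contour controls both centres and the (4S,1'S) hydrocarbon is expected. The step needs 1,6-closure before 7,11-closure, anti-Markovnikov bond formation at C11 and a single deprotonation site; the (2E,6E) geometry and methyl pattern of the natural substrate place each cation where the next bond must form, and the enzyme pocket with its bound diphosphate secures the rest.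

Step 4
Reactants: 5 (S,S)-trichodiene
Product: 7 (5S)-2,5-dimethyl-5-[(1S)-1-methyl-2-methylidenecyclopentyl]cyclohex-2-en-1-one oxime, via nitrosochloride 6 (not isolated)
Conditions: i-AmONO, TMSCl, CH2Cl2, −20 °C; then pyridine, DMF, 60 °C
Reagents that add atoms: isoamyl nitrite, CC(C)CCON=O (N=O transferred as nitrosyl chloride formed with chlorotrimethylsilane, C[Si](C)(C)Cl, whose chlorine appears only in 6)
Why: Nitrosochlorination followed by dehydrochlorination, as known for 1-methylcyclohexene terpenes (limonene to carvoxime): NO+ adds to C2 of the electron-rich trisubstituted alkene with chloride on tertiary C3, the C-nitroso compound tautomerises to the α-chloro oxime and pyridine removes HCl towards C4 to give the conjugated oxime, while the less nucleophilic 1,1-disubstituted C11=C12 bond should stay untouched.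

Step 5
Reactants: 7 conjugated oxime
Product: 8 (5S)-2,5-dimethyl-5-[(1S)-1-methyl-2-methylidenecyclopentyl]cyclohex-2-en-1-one
Conditions: aq. TiCl3, NH4OAc, dioxane/H2O, rt
Reagents that add atoms: water, O
Why: Ti(III)-mediated reductive deoximation, in which the N–O bond is cleaved and the resulting N–H imine hydrolyses in the acetate buffer near neutral pH, which spares the acid-sensitive methylidene group and leaves C6 and C7 untouched.

Step 6
Reactants: 8 enone
Product: 9 (1S,5S)-2,5-dimethyl-5-[(1S)-1-methyl-2-methylidenecyclopentyl]cyclohex-2-en-1-ol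
Conditions: (R)-Me-CBS (0.2 equiv), catecholborane, toluene, −78 °C; aq. NaOH work-up
Reagents that add atoms: none
Why: Corey–Bakshi–Shibata reduction, in which the ketone binds to the catalyst boron with the α-methylalkenyl arm (C3) as the large group and C1H2 as the small one, so the (R)-catalyst should deliver hydride to the Re face of C2 (the face carrying the C14 methyl) and set (2S), which is C1 (S) in the ring name; catecholborane at −78 °C should not hydroborate either alkene.

Step 7
Reactants: 10 caffeic acid
Product: 12 (2E)-3-[3,4-bis(tert-butyldimethylsilyloxy)phenyl]prop-2-enoic acid, via tris-TBS silyl ester 11 (not isolated)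
Conditions: TBSCl, imidazole, DMF, rt; then AcOH, THF/H2O, rt
Reagents that add atoms: tert-butyldimethylsilyl chloride, CC(C)(C)[Si](C)(C)Cl
Why: Exhaustive silylation with TBSCl/imidazole followed by selective hydrolysis of the far more labile silyl ester should leave the two aryl silyl ethers and the E-alkene untouched.

Step 8
Reactants: 9 (1S) allylic alcohol; 12 bis-TBS caffeic acid
Product: 13 (1S,5S)-2,5-dimethyl-5-[(1S)-1-methyl-2-methylidenecyclopentyl]cyclohex-2-en-1-yl (2E)-3-[3,4-bis(tert-butyldimethylsilyloxy)phenyl]prop-2-enoate
Conditions: DCC, DMAP (cat.), CH2Cl2, 0 °C → rt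
Reagents that add atoms: none
Why: Steglich esterification, in which the acid is activated as O-acylisourea and N-acylpyridinium and the C2–O bond of 9 is not broken, so the (2S) configuration is retained.

Step 9
Reactants: 13 bis-TBS ester
Product: 14 (1S,5S)-2,5-dimethyl-5-[(1S)-1-methyl-2-methylidenecyclopentyl]cyclohex-2-en-1-yl (2E)-3-(3,4-dihydroxyphenyl)prop-2-enoate
Conditions: TBAF, AcOH (1:1), THF, 0 °C
Reagents that add atoms: none
Why: Fluoride-induced cleavage of the aryl silyl ethers, buffered with acetic acid so that no phenoxide or alkoxide builds up that could cleave or shift the allylic ester or promote catechol oxidation.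

Compound list
1 | (2E,6E)-farnesol | CC(C)=CCC/C(C)=C/CC/C(C)=C/CO | starting material
2 | (2E,6E)-farnesyl chloride | CC(C)=CCC/C(C)=C/CC/C(C)=C/CCl | intermediate
3 | trisammonium (2E,6E)-farnesyl diphosphate | CC(C)=CCC/C(C)=C/CC/C(C)=C/COP(=O)([O-])OP(=O)([O-])[O-].[NH4+].[NH4+].[NH4+] | intermediate
4 | (3R,6E)-nerolidyl diphosphate (enzyme-bound, written as trisammonium salt) | C=C[C@@](C)(CC/C=C(\C)CCC=C(C)C)OP(=O)([O-])OP(=O)([O-])[O-].[NH4+].[NH4+].[NH4+] | intermediate (not isolated)
5 | (S,S)-trichodiene, (4S)-1,4-dimethyl-4-[(1S)-1-methyl-2-methylidenecyclopentyl]cyclohex-1-ene | C=C1CCC[C@]1(C)[C@@]1(C)CCC(C)=CC1 | intermediate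
6 | nitrosochloride, (4S)-1-chloro-1,4-dimethyl-4-[(1S)-1-methyl-2-methylidenecyclopentyl]-2-nitrosocyclohexane (C1/C2 mixture; in equilibrium with its dimer and α-chloro oxime tautomer) | C=C1CCC[C@]1(C)[C@@]1(C)CCC(C)(Cl)C(N=O)C1 | intermediate (not isolated)
7 | (5S)-2,5-dimethyl-5-[(1S)-1-methyl-2-methylidenecyclopentyl]cyclohex-2-en-1-one oxime (C=N geometry not fixed) | C=C1CCC[C@]1(C)[C@@]1(C)CC=C(C)C(=NO)C1 | intermediate
8 | (5S)-2,5-dimethyl-5-[(1S)-1-methyl-2-methylidenecyclopentyl]cyclohex-2-en-1-one | C=C1CCC[C@]1(C)[C@@]1(C)CC=C(C)C(=O)C1 | intermediate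
9 | (1S,5S)-2,5-dimethyl-5-[(1S)-1-methyl-2-methylidenecyclopentyl]cyclohex-2-en-1-ol | C=C1CCC[C@]1(C)[C@@]1(C)CC=C(C)[C@@H](O)C1 | intermediate
10 | caffeic acid, (2E)-3-(3,4-dihydroxyphenyl)prop-2-enoic acid | O=C(O)/C=C/c1ccc(O)c(O)c1 | starting material
11 | tert-butyldimethylsilyl (2E)-3-[3,4-bis(tert-butyldimethylsilyloxy)phenyl]prop-2-enoate | CC(C)(C)[Si](C)(C)OC(=O)/C=C/c1ccc(O[Si](C)(C)C(C)(C)C)c(O[Si](C)(C)C(C)(C)C)c1 | intermediate (not isolated)
12 | (2E)-3-[3,4-bis(tert-butyldimethylsilyloxy)phenyl]prop-2-enoic acid | O=C(O)/C=C/c1ccc(O[Si](C)(C)C(C)(C)C)c(O[Si](C)(C)C(C)(C)C)c1 | intermediate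
13 | bis-TBS ester of 9 with 12 | C=C1CCC[C@]1(C)[C@@]1(C)CC=C(C)[C@@H](OC(=O)/C=C/c2ccc(O[Si](C)(C)C(C)(C)C)c(O[Si](C)(C)C(C)(C)C)c2)C1 | intermediate
14 | (1S,5S)-2,5-dimethyl-5-[(1S)-1-methyl-2-methylidenecyclopentyl]cyclohex-2-en-1-yl (2E)-3-(3,4-dihydroxyphenyl)prop-2-enoate | C=C1CCC[C@]1(C)[C@@]1(C)CC=C(C)[C@@H](OC(=O)/C=C/c2ccc(O)c(O)c2)C1 | target

Total step count: 9. Longest linear sequence: 8 steps (1, 2, 3, 4, 5, 6, 8, 9); step 7 is a one-step side branch.

Steps most likely to fail

Step 4. The electrophile (NO+ or traces of HCl) may attack the C11=C12 methylidene group or trigger a cationic shift next to quaternary C7, and HCl may be lost towards C15 instead of C4. The fallback sets out from 5 and comes back at 8. Compound 5 would be treated with singlet oxygen (O2, tetraphenylporphyrin, visible light, CH2Cl2, 0 °C). The Schenck ene reaction at the trisubstituted C2=C3 bond with hydrogen transfer from C4 gives the secondary allylic hydroperoxide F1, which carries oxygen on C2 and the alkene at C3=C4. Acetic anhydride, pyridine and DMAP (Kornblum–DeLaMare dehydration) would convert F1 into enone 8. The medium stays neutral and the 1,1-disubstituted bond is a poor ene partner for singlet oxygen. The price is regiochemical: oxygen can also end on C3, or hydrogen can be taken from C15, so F1 would have to be separated from ene isomers.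

Step 6. Facial selectivity may be poor, because the catalyst has to deliver hydride on the ring face that carries the pseudo-axial C14 methyl, against the steric bias of the ring.

Step 5. Cleavage of the conjugated C=N bond may be slow or incomplete, and excess Ti(III) may reduce the enone in a conjugate sense. The fallback avoids nitrogen altogether, sets out from 5 and comes back at 8. Compound 5 would be epoxidised at the more electron-rich trisubstituted bond (mCPBA, NaHCO3, CH2Cl2, 0 °C) to the 2,3-epoxide F2. HCl in Et2O at −40 °C would open it at tertiary C3 to the chlorohydrin F3. Dess–Martin oxidation would give the α-chloro ketone F4, and Li2CO3/LiBr in DMF at 120 °C would remove HCl towards C4 to give 8; this dehydrochlorination of 2-chloro-2-methylcyclohexanones is standard.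

Further compounds
F1 | step 4 | (5S)-2,5-dimethyl-5-[(1S)-1-methyl-2-methylidenecyclopentyl]cyclohex-2-en-1-yl hydroperoxide (C1 epimers) | C=C1CCC[C@]1(C)[C@@]1(C)CC=C(C)C(OO)C1
F2 | step 5 | 2,3-epoxide of 5, 1,4-dimethyl-4-[(1S)-1-methyl-2-methylidenecyclopentyl]-7-oxabicyclo[4.1.0]heptane (epoxide face not fixed) | C=C1CCC[C@]1(C)[C@@]1(C)CCC2(C)OC2C1
F3 | step 5 | chlorohydrin, 2-chloro-2,5-dimethyl-5-[(1S)-1-methyl-2-methylidenecyclopentyl]cyclohexan-1-ol | C=C1CCC[C@]1(C)[C@@]1(C)CCC(C)(Cl)C(O)C1
F4 | step 5 | α-chloro ketone, 2-chloro-2,5-dimethyl-5-[(1S)-1-methyl-2-methylidenecyclopentyl]cyclohexan-1-one | C=C1CCC[C@]1(C)[C@@]1(C)CCC(C)(Cl)C(=O)C1
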